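## The problem

Compound 19 is the 7-O-ether of scopoletin (18) with a bicyclic sesquiterpene alcohol; drimane numbering is used throughout (C1–C10 for the decalin, C11 for the oxymethylene carbon on C9). Rings A and B form a trans-decalin with stereocentres at C3, C5, C9 and C10. Taking the face that carries the C10 methyl as the "methyl face", H5, the C9–C11 bond and the C3 hydroxyl all lie on the other, "open" face, so the C3 hydroxyl is axial and C11 pseudoaxial. Both are the less stable orientations: neither can be reached by equilibration, and hydrogen delivery to an sp2 C9 from the open face would put C11 on the wrong side. C11 must therefore arrive as carbon on the open face, and the C3 carbinol must come from kinetic equatorial hydride attack on a ketone. The quaternary C10 cannot be corrected later and is the centre that can control the others: C5 by enolisation next to a carbonyl, C7 and C9 through the open face of ring B, C3 through the locked chair of ring A. The coumarin (lactone and Michael acceptor) will not survive hydrides, organolithiums or hydroxide, and the C7=C8 alkene and the neopentyl axial carbinol dislike strong acid, so the aryl ether is made last under neutral conditions. Ring B carries methyls on C8 and C10 flanking C9, the pattern of 2,6-dimethylbenzoquinone (used as its monoketal 2), and ring A carries oxygen at C3 beside the gem-dimethyl C4, the pattern of the Me2C-terminated 2-silyloxydiene 4. The bonds C4–C5 and C1–C10 that join them are those of a [4+2] cycloaddition. The extra quinone oxygen at C6 steers regiochemistry as a ketal, allows C5 epimerisation as a ketone, and is then removed.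

## Retrosynthesis

**C11–O bond (19 ⇒ 17 + 18).** The aryl ether is cut first so that the coumarin meets no reducing or basic step. Diol 17 needs no protection, because a primary alcohol competes with an axial, neopentyl secondary one. The forward reaction must be a neutral redox etherification that leaves the C3 carbinol alone.

**C3–H bond (17 ⇒ 16 ⇒ 15).** The axial alcohol comes from ketone 16 by equatorial attack of a bulky borohydride. That reagent would also reduce an enone or a coumarin in the conjugate sense, so the ketone is kept masked as the silyl enol ether 15 until ring B holds only an isolated alkene, and it is reduced before 18 is attached.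

**C9–C11 bond (15 ⇒ 14 ⇒ 13).** A [2,3]-Wittig–Still shift is cut here rather than a hydroboration or aldehyde route. Those would deliver hydrogen to C9 from the open face, or equilibrate C11 into the equatorial position, and give the C9 epimer. The sigmatropic shift carries a CH2O unit from the C7 oxygen to C9 on the same face and moves the alkene to C7=C8. The precursor 13 has one carbon fewer and only needs the C7 hydroxyl on the open face.

**C7–O and C8=C9 (13 ⇒ 12 ⇒ 11).** Allylic alcohol 13 is the Wharton transposition product of epoxy ketone 12. Epoxide 12 comes from enone 11 by nucleophilic epoxidation, which attacks C7 axially on the open face. The C9 carbonyl is thus turned into the vinylic C9–H that the sigmatropic shift needs.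

**C6 oxygen (11 ⇒ 10 ⇒ 9 ⇒ 8 ⇒ 7).** Enone 11 is the trans-enedione 7 without its C6 carbonyl. Site-selective 1,2-reduction at C6 gives 8, acetylation gives 9, and reductive cleavage of the γ-acetoxy enone (through the deconjugated ketone 10) removes the oxygen while keeping the C9 enone. After this C5 can no longer epimerise.

**C5 configuration and ketal (7 ⇒ 6 ⇒ 5).** The trans fusion is not asked of the cycloaddition. The cis adduct 5 is unmasked to the cis-enedione 6, and C5, now α to the C6 ketone, is equilibrated; C10 is quaternary and cannot move or aromatise. The forward step must spare the silyl enol ether.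

**C4–C5 and C1–C10 (5 ⇒ 2 + 4), the key cut.** Ring A is removed as diene 4. The dienophile is the C6 monoketal 2 and not the free quinone, for three reasons:
- A Lewis acid on the free quinone binds the unhindered C6 carbonyl and makes the methyl-bearing C10 the electrophilic carbon.
- That either pairs the Me2C terminus with C10 or presses the bulky diene end against the catalyst.
- In 2 the only carbonyl is C9=O and its β-carbon is C5, so activation, enol ether polarity and sterics agree.

The forward step must set C10 in absolute terms with a chiral Lewis acid.

**Building blocks (2 ⇒ 1; 4 ⇒ 3).** Ketal 2 is one oxidative dearomatisation from phenol 1. Diene 4 is one silylation from enone 3, which can enolise on one side only.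

## Roads not taken

**Alternative 1:** The cut is C7–C8 and C8–C9, so ring B is grown from a five-membered ring by inserting C8 with its methyl. In the forward sense the silyl enol ether A1 of a trans-fused hydrindanone takes up a zinc ethylidene carbenoid to give siloxycyclopropane A2. Oxidative opening and elimination would then give the same C9 enone array as 11, with C3 already a protected carbinol.
- Merits: the absolute configuration at C10 can come from a thoroughly established amino-acid-catalysed annulation, the C3 carbinol is set early, and the enol ether can form on one side only. In certainty of absolute control this road is better than the chosen one.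
- Weak points: C5 in A1 is not α to the ketone, so a wrong ring fusion cannot be repaired, and trans-hydrindanes beside a gem-dimethyl carbon are hard to secure. Ethylidene transfer gives diastereomers on a hindered enol ether. The extra methyl makes the choice between the two cyclopropane bonds in the opening less sure.
- Comparison: A2 still needs the whole C9 sequence of steps 8–11, so it only replaces steps 1–7, and with a longer linear preparation of A1. The chosen plan sets against it one convergent step for ring A and a correctable C5.

**Alternative 2:** The cut is C5–C10 and C8–C9, opening both rings to the acyclic trienal A3. Its 2-silyloxydiene adds to the tethered α-substituted enal, thermally or with a Lewis acid, to give decalin A4.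
- Merits: both rings and four stereocentres form at once, the ring fusion is trans from the start, and C11 is already on C9 in the right relative sense. If it worked, the four-step C9 sequence of the chosen plan would be unnecessary.
- Weak points: the angular formyl group of A4 must be reduced to a methyl at a neopentyl centre. The C6 enol ether oxygen must be deleted and the alkene moved from C6=C7 to C7=C8. The C8 stereocentre is built only to be destroyed. A3 needs a geometrically pure trisubstituted enal, a Z silyl dienol ether next to a quaternary carbon and the C3 carbinol, all made linearly. Facial and endo/exo control rest on one tether stereocentre.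
- Comparison: the chosen plan is longer at C9 but each stereocentre there is set by a stereospecific or strongly biased step, and its precursors are two one-step compounds.

**Alternative 3:** The cut is C9–C10 and C7–C8. The ring A ethoxydiene A5 adds to the α,β-bond of ethyl buta-2,3-dienoate A6 to give A7.
- Merits: the regiochemistry is electronically matched, C11 arrives at the ester oxidation level, the exocyclic methylene is a ready precursor of the C7=C8 alkene, and ring A with its carbinol is accessible enantiopure by established ketone reductions. For C11 this is shorter than the chosen plan.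
- Weak points: the quaternary C10 must form from a tetrasubstituted diene terminus in an intermolecular reaction with a modest dienophile. Face selection depends on a carbinol three carbons away. The C9 ester must emerge anti to the C10 methyl, in the axial orientation, at a centre that is α to an ester and allylic, so base or the later alkene isomerisation would drive it to the equatorial epimer. C5 and the C6 oxygen need the same correction and deletion as in the chosen plan.
- Comparison: the chosen plan sets against the shorter C11 entry a catalyst-controlled C10 and a C9 centre formed last, suprafacially, and never epimerisable.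

Key step: step 3

Assumption: one enantiomer of the BINOL titanium catalyst is used in step 3; which ligand antipode gives the (10R) series is to be settled by correlation of the first batch of 7, and 1 and 3 are taken as catalogue compounds.

## Route

Step 1
Reactants: 1 4-methoxy-2,6-dimethylphenol
Product: 2 4,4-dimethoxy-2,6-dimethylcyclohexa-2,5-dien-1-one
Conditions: PhI(OAc)2, MeOH, 0 °C
Reagents that add atoms: methanol, CO
Why: Oxidative dearomatisation of a para-alkoxyphenol; the aryloxyiodane collapses to a cation that methanol captures at the para carbon to give the quinone monoketal. No stereocentre is formed.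

Step 2
Reactants: 3 4-methylpent-1-en-3-one
Product: 4 4-methyl-3-(triisopropylsilyloxy)penta-1,3-diene
Conditions: TIPSOTf, Et3N, CH2Cl2, 0 °C → rt
Reagents that add atoms: triisopropylsilyl trifluoromethanesulfonate, CC(C)[Si](C(C)C)(C(C)C)OS(=O)(=O)C(F)(F)F
Why: Soft enolisation and O-silylation; the isopropyl methine is the only enolisable position, so a single dienol ether can form, and its new terminus carries two identical methyls.

Step 3
Reactants: 2 4,4-dimethoxy-2,6-dimethylcyclohexa-2,5-dien-1-one; 4 4-methyl-3-(triisopropylsilyloxy)penta-1,3-diene
Product: 5 (5S,10R)-6,6-dimethoxy-3-(triisopropylsilyloxy)-11-nordrima-2,7-dien-9-one, cis-fused (H5 and the C10 methyl on the same face)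
Conditions: BINOL, TiCl2(OiPr)2 (15 mol % each, ligand enantiomer giving the 10R configuration), 4 Å MS, CH2Cl2, −40 → 0 °C
Reagents that add atoms: none
Why: Lewis-acid-catalysed Diels–Alder reaction, most probably a Mukaiyama–Michael addition followed by Michael ring closure: titanium binds the only carbonyl of 2 (C9=O), the Me2C terminus of the enol ether in 4 adds to the β-carbon C5, and the C10 titanium enolate closes onto the CH2 terminus of the silyloxyallyl cation, which restores the silyl enol ether at C2=C3. The closest known reaction type is the BINOL–titanium-catalysed enantioselective Diels–Alder reaction of 1,4-quinone monoketals with dienes, together with Lewis-acid-promoted cycloadditions of hindered 2-silyloxydienes to hindered cycloalkenones. Ring A closes as a six-membered ring in a formal [4+2] mode; in the stepwise picture the second bond is a 6-endo-trig Michael addition whose tether, fixed at C5, can reach the π-face of the C10 enolate only from its own side, so the fusion is cis. C5 is set by the face of 2 that the chiral titanium complex leaves open, and C10 follows from C5 through the cis closure; because C5 is epimerised later, this face choice fixes C10 and hence the absolute configuration of 19. The step needs the orientation Me2C→C5 and CH2→C10, which the substrate secures: with C6 masked, carbonyl activation, enol ether polarity and sterics all point the same way, the alternative being a bond between two fully substituted carbons. It also needs enantioface selection, which rests on the catalyst alone because the two enone units of 2 are homotopic and their faces enantiotopic. Endo/exo selectivity is irrelevant since neither diene terminus is stereogenic, and the bulky TIPS group is chosen to keep silyl transfer and achiral silyl-cation catalysis slow.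

Step 4
Reactants: 5 (5S,10R)-6,6-dimethoxy-3-(triisopropylsilyloxy)-11-nordrima-2,7-dien-9-one
Product: 7 (5R,10R)-3-(triisopropylsilyloxy)-11-nordrima-2,7-diene-6,9-dione, trans-fused, via cis-enedione 6 (not isolated)
Conditions: 10% aq. oxalic acid on SiO2, CH2Cl2, rt; then DBU (0.2 equiv), CH2Cl2, rt
Reagents that add atoms: water, O
Why: Acetal hydrolysis, which starts by fast O-protonation, should outrun the rate-limiting C-protonation of the hindered TIPS enol ether beside quaternary C4. The freed C6 ketone makes H5 acidic, and base equilibration through the C5 enolate is expected to place H5 on the open face (trans fusion), with quaternary C10 untouched.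

Step 5
Reactants: 7 (5R,10R)-3-(triisopropylsilyloxy)-11-nordrima-2,7-diene-6,9-dione
Product: 8 (5R,6S,10R)-6-hydroxy-3-(triisopropylsilyloxy)-11-nordrima-2,7-dien-9-one
Conditions: NaBH4, CeCl3·7H2O, MeOH, −78 °C
Reagents that add atoms: none
Why: Luche 1,2-reduction; the C9 carbonyl is flanked by quaternary C10 and the C8 methyl, so hydride should go to C6, from the open face away from the axial C10 and C4 methyls. The new C6 centre (hydroxyl on the methyl face) is lost again in step 7.

Step 6
Reactants: 8 (5R,6S,10R)-6-hydroxy-3-(triisopropylsilyloxy)-11-nordrima-2,7-dien-9-one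
Product: 9 (5R,6S,10R)-6-acetoxy-3-(triisopropylsilyloxy)-11-nordrima-2,7-dien-9-one
Conditions: Ac2O, Et3N, DMAP (cat.), CH2Cl2, rt
Reagents that add atoms: acetic anhydride, CC(=O)OC(C)=O
Why: DMAP-catalysed acylation turns the allylic hydroxyl into a leaving group; no stereocentre changes.

Step 7
Reactants: 9 (5R,6S,10R)-6-acetoxy-3-(triisopropylsilyloxy)-11-nordrima-2,7-dien-9-one
Product: 11 (5R,10R)-3-(triisopropylsilyloxy)-11-nordrima-2,7-dien-9-one, via β,γ-unsaturated ketone 10 (not isolated)
Conditions: SmI2 (2.2 equiv), THF/MeOH, −78 °C; then DBU, CH2Cl2, rt
Reagents that add atoms: none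
Why: Reductive cleavage of a γ-acyloxy enone: two-electron reduction of the enone expels acetate and gives a samarium dienolate, whose kinetic α-protonation gives 10. Base then moves the alkene back into conjugation as the C7=C8 enone, and with C6 now a methylene the trans fusion is fixed.

Step 8
Reactants: 11 (5R,10R)-3-(triisopropylsilyloxy)-11-nordrima-2,7-dien-9-one
Product: 12 (5R,7S,8S,10R)-7,8-epoxy-3-(triisopropylsilyloxy)-11-nordrim-2-en-9-one (epoxide on the open face)
Conditions: t-BuOOH, Triton B (cat.), THF, 0 °C → rt
Reagents that add atoms: tert-butyl hydroperoxide, CC(C)(C)OO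
Why: Weitz–Scheffer nucleophilic epoxidation, as for 2-methylcyclohexenones: the peroxide anion adds to C7 axially on the face opposite the C10 methyl and the enolate closes on the same face, which sets C7 and C8. The electron-rich enol ether is inert to a nucleophilic oxidant.

Step 9
Reactants: 12 (5R,7S,8S,10R)-7,8-epoxy-3-(triisopropylsilyloxy)-11-nordrim-2-en-9-one
Product: 13 (5S,7S,10S)-3-(triisopropylsilyloxy)-11-nordrima-2,8-dien-7-ol (hydroxyl on the open face)
Conditions: N2H4·H2O, AcOH (cat.), MeOH, 0 °C → rt
Reagents that add atoms: none
Why: Wharton transposition: the C9 hydrazone opens the epoxide to an allylic diazene that loses N2, giving C8=C9 with a vinylic C9–H. The C7–O bond is not touched, so the hydroxyl stays on the open face, pseudoaxial.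

Step 10
Reactants: 13 (5S,7S,10S)-3-(triisopropylsilyloxy)-11-nordrima-2,8-dien-7-ol
Product: 14 (5S,7S,10S)-7-[(tributylstannyl)methoxy]-3-(triisopropylsilyloxy)-11-nordrima-2,8-diene
Conditions: KH, 18-crown-6 (cat.), ICH2SnBu3, THF, 0 °C → rt
Reagents that add atoms: tributyl(iodomethyl)stannane, CCCC[Sn](CCCC)(CCCC)CI
Why: Williamson etherification of the potassium alkoxide with a primary iodide; no stereocentre is affected.

Step 11
Reactants: 14 (5S,7S,10S)-7-[(tributylstannyl)methoxy]-3-(triisopropylsilyloxy)-11-nordrima-2,8-diene
Product: 15 (5S,9S,10R)-3-(triisopropylsilyloxy)drima-2,7-dien-11-ol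
Conditions: n-BuLi, THF, −78 → −20 °C; then H2O
Reagents that add atoms: none
Why: Wittig–Still [2,3]-sigmatropic rearrangement: tin–lithium exchange gives the α-alkoxymethyllithium, which bonds to C9 on the face of the pseudoaxial C7–O bond while the alkene moves to C7=C8. The suprafacial shift transfers the C7 configuration to C9, placing C11 on the open face.

Step 12
Reactants: 15 (5S,9S,10R)-3-(triisopropylsilyloxy)drima-2,7-dien-11-ol
Product: 16 (5S,9S,10R)-11-hydroxydrim-7-en-3-one
Conditions: TBAF, AcOH, THF, 0 °C → rt
Reagents that add atoms: none
Why: Fluoride cleaves the Si–O bond and the buffered enolate is protonated at C2, unveiling the C3 ketone without acid that could move the C7=C8 alkene.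

Step 13
Reactants: 16 (5S,9S,10R)-11-hydroxydrim-7-en-3-one
Product: 17 (3S,5S,9S,10R)-drim-7-ene-3,11-diol
Conditions: K-Selectride (K[sBu3BH], 3 equiv), THF, −78 °C; then H2O
Reagents that add atoms: none
Why: The bulky trialkylborohydride attacks the C3 ketone of the locked chair from the equatorial side, as with 4,4-dimethyl-3-ketones of trans-decalins, giving the axial alcohol on the open face. It is used here because ring B no longer holds an enone and the coumarin is not yet present.

Step 14
Reactants: 17 (3S,5S,9S,10R)-drim-7-ene-3,11-diol; 18 scopoletin (7-hydroxy-6-methoxy-2H-chromen-2-one)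
Product: 19 7-{[(3S,5S,9S,10R)-3-hydroxydrim-7-en-11-yl]oxy}-6-methoxy-2H-chromen-2-one
Conditions: PPh3, DIAD, THF, 0 °C → rt
Reagents that add atoms: none
Why: Mitsunobu etherification of an acidic phenol; the primary C11 hydroxyl is activated in preference to the axial, neopentyl C3 hydroxyl, and C11 is not stereogenic, so no centre is touched.

## Compound list

1 | 4-methoxy-2,6-dimethylphenol | COc1cc(C)c(O)c(C)c1 | starting material
2 | 4,4-dimethoxy-2,6-dimethylcyclohexa-2,5-dien-1-one | COC1(OC)C=C(C)C(=O)C(C)=C1 | intermediate
3 | 4-methylpent-1-en-3-one | C=CC(=O)C(C)C | starting material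
4 | 4-methyl-3-(triisopropylsilyloxy)penta-1,3-diene | C=CC(O[Si](C(C)C)(C(C)C)C(C)C)=C(C)C | intermediate
5 | (5S,10R)-6,6-dimethoxy-3-(triisopropylsilyloxy)-11-nordrima-2,7-dien-9-one, cis-fused | O=C1C(C)=CC(OC)(OC)[C@H]2C(C)(C)C(O[Si](C(C)C)(C(C)C)C(C)C)=CC[C@]21C | intermediate
6 | (5S,10R)-3-(triisopropylsilyloxy)-11-nordrima-2,7-diene-6,9-dione, cis-fused | O=C1C(C)=CC(=O)[C@H]2C(C)(C)C(O[Si](C(C)C)(C(C)C)C(C)C)=CC[C@]21C | intermediate
7 | (5R,10R)-3-(triisopropylsilyloxy)-11-nordrima-2,7-diene-6,9-dione, trans-fused | O=C1C(C)=CC(=O)[C@@H]2C(C)(C)C(O[Si](C(C)C)(C(C)C)C(C)C)=CC[C@]21C | intermediate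
8 | (5R,6S,10R)-6-hydroxy-3-(triisopropylsilyloxy)-11-nordrima-2,7-dien-9-one (expected C6 epimer; either serves) | O=C1C(C)=C[C@H](O)[C@@H]2C(C)(C)C(O[Si](C(C)C)(C(C)C)C(C)C)=CC[C@]21C | intermediate
9 | (5R,6S,10R)-6-acetoxy-3-(triisopropylsilyloxy)-11-nordrima-2,7-dien-9-one | O=C1C(C)=C[C@H](OC(C)=O)[C@@H]2C(C)(C)C(O[Si](C(C)C)(C(C)C)C(C)C)=CC[C@]21C | intermediate
10 | (5R,10R)-3-(triisopropylsilyloxy)-11-nordrima-2,6-dien-9-one (C8 epimers) | O=C1C(C)C=C[C@@H]2C(C)(C)C(O[Si](C(C)C)(C(C)C)C(C)C)=CC[C@]21C | intermediate
11 | (5R,10R)-3-(triisopropylsilyloxy)-11-nordrima-2,7-dien-9-one | O=C1C(C)=CC[C@@H]2C(C)(C)C(O[Si](C(C)C)(C(C)C)C(C)C)=CC[C@]21C | intermediate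
12 | (5R,7S,8S,10R)-7,8-epoxy-3-(triisopropylsilyloxy)-11-nordrim-2-en-9-one | O=C1[C@@]2(C)O[C@H]2C[C@@H]3C(C)(C)C(O[Si](C(C)C)(C(C)C)C(C)C)=CC[C@]31C | intermediate
13 | (5S,7S,10S)-3-(triisopropylsilyloxy)-11-nordrima-2,8-dien-7-ol | CC1=C[C@]2(C)CC=C(O[Si](C(C)C)(C(C)C)C(C)C)C(C)(C)[C@H]2C[C@@H]1O | intermediate
14 | (5S,7S,10S)-7-[(tributylstannyl)methoxy]-3-(triisopropylsilyloxy)-11-nordrima-2,8-diene | CC1=C[C@]2(C)CC=C(O[Si](C(C)C)(C(C)C)C(C)C)C(C)(C)[C@H]2C[C@@H]1OC[Sn](CCCC)(CCCC)CCCC | intermediate
15 | (5S,9S,10R)-3-(triisopropylsilyloxy)drima-2,7-dien-11-ol | OC[C@H]1C(C)=CC[C@@H]2C(C)(C)C(O[Si](C(C)C)(C(C)C)C(C)C)=CC[C@]21C | intermediate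
16 | (5S,9S,10R)-11-hydroxydrim-7-en-3-one | OC[C@H]1C(C)=CC[C@@H]2C(C)(C)C(=O)CC[C@]21C | intermediate
17 | (3S,5S,9S,10R)-drim-7-ene-3,11-diol | OC[C@H]1C(C)=CC[C@@H]2C(C)(C)[C@@H](O)CC[C@]21C | intermediate
18 | scopoletin (7-hydroxy-6-methoxy-2H-chromen-2-one) | COc1cc2ccc(=O)oc2cc1O | starting material
19 | 7-{[(3S,5S,9S,10R)-3-hydroxydrim-7-en-11-yl]oxy}-6-methoxy-2H-chromen-2-one | COc1cc2ccc(=O)oc2cc1OC[C@H]1C(C)=CC[C@@H]2C(C)(C)[C@@H](O)CC[C@]21C | target

## Step count and least certain steps

Total: 14 steps. Longest linear sequence: 13 steps (1 → 2 → 5 → … → 19, or equally 3 → 4 → 5 → … → 19).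

**Step 3 (key step).** Bond formation at C5, next to the ketal carbon and with a fully substituted nucleophilic terminus, may be too slow for a mild titanium Lewis acid. The acid may instead ionise the ketal, and face discrimination may be weak because the carbonyl of 2 is flanked by two methyl-bearing carbons. The fallback drops the ketal. It sets out from 4 and commercial 2,6-dimethyl-1,4-benzoquinone F1, a far stronger dienophile, and uses the B-o-tolyl oxazaborolidine from (S)-α,α-diphenylprolinol activated with HNTf2 in CH2Cl2 at −78 °C, a catalyst class established for this quinone with 2-silyloxydienes. The Lewis acid then sits on the C6 carbonyl, the C1–C10 bond has to lead, and the orientation rests on the fact that the Me2C terminus cannot bond to the methyl-bearing carbon. The product is 6, and the route is rejoined at 7 after the DBU stage of step 4.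

**Step 4.** The cis/trans equilibration at C5 may stop short or lie on the cis side, because C9 and C6 are both trigonal and the usual preference for a trans-decalin is weakened by the C4 methyls. The fallback replaces thermodynamic by kinetic control. It sets out from 6 (step 4 run without base): LiHMDS in THF at −78 °C gives the lithium dienolate F2, which is added to AcOH/THF at −78 °C so that C5 is protonated from the open face, opposite the adjacent axial C10 methyl. It comes back to the route at 7.

**Step 5.** Hydride may not discriminate well enough between the two enedione carbonyls, since both are hindered, and acylation of the resulting crowded hydroxyl may be slow. The fallback removes the C6 oxygen by condensation chemistry. It sets out from 7: p-toluenesulfonylhydrazide condenses with the C6 carbonyl, the only one without a quaternary neighbour, to give the tosylhydrazone F3. Catecholborane followed by NaOAc·3H2O reduces the unsaturated hydrazone with alkene transposition through the allylic diazene. The product is 10, which the DBU stage of step 7 converts to 11; steps 5, 6 and the SmI2 stage are bypassed.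

**Step 9.** Hydrazone formation at the neopentyl C9 carbonyl may be slower than attack of hydrazine on the epoxide or decomposition of the diazene, a known weakness of Wharton reactions on hindered ketones. The fallback makes the same transposition by a radical path. It sets out from 12: NaBH4 gives the epoxy alcohol F4 (either C9 epimer serves; drawn for hydride attack from the open face), and 1,1'-thiocarbonyldiimidazole gives the imidazolyl thiocarbonate F5. Bu3SnH/AIBN in toluene at 80 °C generates the C9 radical, which opens the epoxide to the C7 alkoxy radical and, after hydrogen transfer, comes back to the route at 13.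

**Step 11.** O-alkylation and tin–lithium exchange are routine, but the rearrangement must form a bond at C9 beside quaternary C10; a [1,2]-shift or simple protonation of the carbanion may compete. The fallback delivers the carbon by axial conjugate addition. It sets out from 13: MnO2 gives the transposed enone F6. Copper-catalysed addition of (isopropoxydimethylsilyl)methylmagnesium chloride (CuI, TMSCl, THF) attacks C9 axially on the open face, and the enolate is trapped with PhNTf2 as enol triflate F7. Pd(OAc)2/PPh3 with HCO2H and Bu3N reduces the triflate to the C7=C8 alkene F8, and Tamao oxidation (H2O2, KF, KHCO3) converts the C–Si bond into the C11 hydroxyl. It comes back to the route at 15.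

## Further compounds

F1 | step 3 | 2,6-dimethyl-1,4-benzoquinone | CC1=CC(=O)C=C(C)C1=O
F2 | step 4 | lithium C5 dienolate of 6 (lithium (10R)-6-oxido-3-(triisopropylsilyloxy)-11-nordrima-2,5,7-trien-9-one) | O=C1C(C)=CC([O-])=C2C(C)(C)C(O[Si](C(C)C)(C(C)C)C(C)C)=CC[C@]21C.[Li+]
F3 | step 5 | C6 p-toluenesulfonylhydrazone of 7 (hydrazone geometry not defined) | O=C1C(C)=CC(=NNS(=O)(=O)c2ccc(C)cc2)[C@@H]3C(C)(C)C(O[Si](C(C)C)(C(C)C)C(C)C)=CC[C@]31C
F4 | step 9 | (5S,7S,8R,10R)-7,8-epoxy-3-(triisopropylsilyloxy)-11-nordrim-2-en-9-ol (C9 hydroxyl drawn on the methyl face) | O[C@@H]1[C@@]2(C)O[C@H]2C[C@@H]3C(C)(C)C(O[Si](C(C)C)(C(C)C)C(C)C)=CC[C@]31C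
F5 | step 9 | O-(C9) imidazole-1-carbothioate of F4 | S=C(O[C@@H]1[C@@]2(C)O[C@H]2C[C@@H]3C(C)(C)C(O[Si](C(C)C)(C(C)C)C(C)C)=CC[C@]31C)n1ccnc1
F6 | step 11 | (5S,10S)-3-(triisopropylsilyloxy)-11-nordrima-2,8-dien-7-one | CC1=C[C@]2(C)CC=C(O[Si](C(C)C)(C(C)C)C(C)C)C(C)(C)[C@H]2CC1=O
F7 | step 11 | (5S,9R,10R)-11-(isopropoxydimethylsilyl)-3-(triisopropylsilyloxy)drima-2,7-dien-7-yl trifluoromethanesulfonate | CC(C)O[Si](C)(C)C[C@H]1C(C)=C(OS(=O)(=O)C(F)(F)F)C[C@@H]2C(C)(C)C(O[Si](C(C)C)(C(C)C)C(C)C)=CC[C@]21C
F8 | step 11 | (5S,9S,10R)-11-(isopropoxydimethylsilyl)-3-(triisopropylsilyloxy)drima-2,7-diene | CC(C)O[Si](C)(C)C[C@H]1C(C)=CC[C@@H]2C(C)(C)C(O[Si](C(C)C)(C(C)C)C(C)C)=CC[C@]21C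
A1 | alternative 1 | trimethylsilyl enol ether of the trans-fused hydrindanone (ring B without C8, C3 as TBS ether) | C[Si](C)(C)OC1=CC[C@@H]2C(C)(C)[C@@H](O[Si](C)(C)C(C)(C)C)CC[C@]21C
A2 | alternative 1 | methyl-substituted siloxycyclopropane fused to the hydrindane | C[Si](C)(C)O[C@]12[C@H](C)[C@H]1C[C@@H]3C(C)(C)[C@@H](O[Si](C)(C)C(C)(C)C)CC[C@]32C
A3 | alternative 2 | acyclic trienal with (E)-enal and (Z,E)-2-silyloxydiene | COc1ccc(COC/C=C(/C=O)CC[C@H](O[Si](C)(C)C(C)(C)C)C(C)(C)/C=C(O[Si](CC)(CC)CC)/C=C/C)cc1
A4 | alternative 2 | trans-decalin with angular formyl at C10, C6 silyl enol ether and C9 alkoxymethyl | COc1ccc(COC[C@H]2[C@H](C)C=C(O[Si](CC)(CC)CC)[C@@H]3C(C)(C)[C@@H](O[Si](C)(C)C(C)(C)C)CC[C@]32C=O)cc1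
A5 | alternative 3 | ring A 2-ethoxydiene (1-(1-ethoxyvinyl)cyclohexene with C3 TBS ether) | C=C(OCC)C1=C(C)CC[C@H](O[Si](C)(C)C(C)(C)C)C1(C)C
A6 | alternative 3 | ethyl buta-2,3-dienoate | C=C=CC(=O)OCC
A7 | alternative 3 | bicyclic C6 enol ether with C9 ester, C8 exocyclic methylene and C10 methyl | CCOC(=O)[C@H]1C(=C)CC(OCC)=C2C(C)(C)[C@@H](O[Si](C)(C)C(C)(C)C)CC[C@]21C
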